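**Plan**

Ring letters: A = the trioxygenated ring bearing the carbinol carbon, B = the para-phenylene, C = the 1,2,3-trisubstituted ring, D = the meta-phenylene.
Cuts, in order: the O-protecting groups; the bond between C4 of ring B and the neighbouring CH2 of the saturated CH2–CH2 bridge to ring C (this opens the 18-membered ring); the C(=O)–CH2 bond of a ring A/ring D deoxybenzoin; the two diaryl ether C–O bonds (O–ring B and O–ring C).
Enabling feature: C4 of ring B lies para to the A–O–B oxygen and is flanked by two C–H positions, and both bridge carbons are sp3. This bond can therefore be made from a ring-B iodide and a flexible primary alkylborane grown on a ring-C vinyl group.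
Forward: C/D ether by SNAr, then methylenation; A/B ether by Ullmann coupling; union of the halves by decarboxylative Claisen condensation; the macrocycle is the only ring formed and closes in step 9; two deprotections finish the route.
Stereochemistry: the single (S)-carbinol centre is set by catalyst control in an asymmetric transfer hydrogenation of the open-chain ketone and is carried on as a silyl ether. No later step breaks its C–O or C–H bond.

Key step: step 9

Remark: the descriptor (S) follows from the SMILES with the priorities O > C1 of ring A > CH2 > H.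
Remark: 2-fluoro-3-hydroxybenzaldehyde is taken as a catalogue compound. It is used so that ring C carries a benzyl ether that leaves in the final hydrogenolysis, and no Lewis-acidic demethylation is needed next to the carbinol.

**Step 1**
Reactants: 1 2-fluoro-3-hydroxybenzaldehyde
Product: 2 3-(benzyloxy)-2-fluorobenzaldehyde
Conditions: BnBr (1.1 equiv), K2CO3, DMF, rt
Reagents that add atoms: benzyl bromide, BrCc1ccccc1
Why: Williamson ether synthesis, in which the phenoxide of 1 is benzylated at room temperature while the aldehyde and the aryl fluoride stay inert.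

**Step 2**
Reactants: 2 3-(benzyloxy)-2-fluorobenzaldehyde; 3 3-hydroxyphenylacetic acid
Product: 4 2-{3-[2-(benzyloxy)-6-formylphenoxy]phenyl}acetic acid
Conditions: K2CO3 (3 equiv), DMSO, 110 °C, Ar; then aq. HCl to pH 3
Reagents that add atoms: none
Why: Nucleophilic aromatic substitution (SNAr, addition–elimination), in which the ortho-formyl group stabilises the Meisenheimer adduct so that the phenoxide of 3 displaces fluoride, while the carboxylate is too weak a nucleophile to compete and, being anionic, keeps its neighbouring CH2 from condensing with the aldehyde.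

**Step 3**
Reactants: 4 2-{3-[2-(benzyloxy)-6-formylphenoxy]phenyl}acetic acid
Product: 5 2-{3-[2-(benzyloxy)-6-ethenylphenoxy]phenyl}acetic acid
Conditions: Ph3PCH3Br (2.5 equiv), KOtBu (3.5 equiv), THF, 0 °C to rt; then aq. citric acid
Reagents that add atoms: methyltriphenylphosphonium bromide, C[P+](c1ccccc1)(c1ccccc1)c1ccccc1.[Br-]
Why: Wittig methylenation, in which the non-stabilised ylide turns the aryl aldehyde into the terminal styrene while the acid travels as its potassium salt, which also allows the phosphine oxide to be removed by acid–base extraction.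

**Step 4**
Reactants: 6 methyl gallate
Product: 7 methyl 3,4-bis(benzyloxy)-5-hydroxybenzoate
Conditions: BnBr (2.0 equiv), K2CO3 (2.1 equiv), DMF, rt; chromatography
Reagents that add atoms: benzyl bromide, BrCc1ccccc1
Why: Williamson ether synthesis under stoichiometric control, in which the 4-OH (para to the ester, most acidic) is alkylated first and one of the two equivalent flanking OH groups second, so that two equivalents of bromide should stop mainly at the 3,4-diether, separable from under- and over-alkylated material on this inexpensive substrate.

**Step 5**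
Reactants: 7 methyl 3,4-bis(benzyloxy)-5-hydroxybenzoate; 8 1,4-diiodobenzene (4 equiv)
Product: 9 methyl 3,4-bis(benzyloxy)-5-(4-iodophenoxy)benzoate
Conditions: CuI (20 mol %), N,N-dimethylglycine·HCl (40 mol %), Cs2CO3 (2.5 equiv), dry 1,4-dioxane, 90 °C
Reagents that add atoms: none
Why: Ullmann diaryl ether synthesis with amino-acid-ligated copper(I), in which the only free phenol of 7 couples with one C–I bond of 8, and the excess of 8 together with the lower reactivity of the now electron-richer iodide of 9 should hold the reaction at the mono-ether.

**Step 6**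
Reactants: 5 2-{3-[2-(benzyloxy)-6-ethenylphenoxy]phenyl}acetic acid (1.2 equiv); 9 methyl 3,4-bis(benzyloxy)-5-(4-iodophenoxy)benzoate
Product: 11 1-[3,4-bis(benzyloxy)-5-(4-iodophenoxy)phenyl]-2-{3-[2-(benzyloxy)-6-ethenylphenoxy]phenyl}ethan-1-one (open-chain deoxybenzoin), via β-keto acid 10 (not isolated)
Conditions: LiHMDS (4 equiv), THF, −20 °C to rt; then 1 M HCl, rt (−CO2)
Reagents that add atoms: none
Why: Decarboxylative crossed Claisen condensation, in which the amide base converts 5 into its enediolate, the non-enolisable benzoate 9 acylates it at carbon, and the β-keto acid 10 released on acidification loses CO2, while LiHMDS neither exchanges with the aryl iodide nor adds to the styrene.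

**Step 7**
Reactants: 11 open-chain deoxybenzoin
Product: 12 (1S)-1-[3,4-bis(benzyloxy)-5-(4-iodophenoxy)phenyl]-2-{3-[2-(benzyloxy)-6-ethenylphenoxy]phenyl}ethan-1-ol
Conditions: RuCl[(S,S)-TsDPEN](p-cymene) (2 mol %), HCO2H/Et3N (5:2), CH2Cl2, 30 °C
Reagents that add atoms: none
Why: Noyori–Ikariya asymmetric transfer hydrogenation, in which the (S,S)-configured Ru hydride transfers H−/H+ through the outer-sphere six-membered transition state with the carbonyl-conjugated ring A held under the η6-cymene by a CH/π contact, so hydride should reach the Re face and give the (S)-alcohol (the same sense as acetophenone to (S)-1-phenylethanol), with the unpolarised vinyl group and the C–I bond left alone.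

**Step 8**
Reactants: 12 (S)-alcohol
Product: 13 tert-butyldimethylsilyl ether of 12 with (S) configuration (open-chain precursor with ring-C vinyl group and ring-B iodide)
Conditions: TBSCl (1.5 equiv), imidazole (3 equiv), DMF, rt
Reagents that add atoms: tert-butyldimethylsilyl chloride, CC(C)(C)[Si](C)(C)Cl
Why: Imidazole-promoted O-silylation forms only an O–Si bond, so the configuration is retained, and it shields the hydroxyl from 9-BBN and from palladium alkoxide oxidation pathways in the next step.

**Step 9**
Reactants: 13 (S)-silyl ether with ring-C vinyl group and ring-B iodide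
Product: 15 (S)-O-TBS tri-O-benzyl macrocycle (18-membered ring closed at ring B C4–CH2), via alkyl-9-BBN borane 14 (not isolated)
Conditions: 9-BBN (0.5 M in THF, 2 equiv), THF, 0 °C to rt; degassed H2O; then syringe-pump addition over 12 h to PdCl2(dppf)·CH2Cl2 (20 mol %), AsPh3 (20 mol %), Cs2CO3 (4 equiv), DMF/THF/H2O, 60 °C, final ca. 1 mM
Reagents that add atoms: 9-BBN (9-borabicyclo[3.3.1]nonane), B1C2CCCC1CCC2 (its boron cage is held only by intermediate 14 and leaves again in the coupling; 15 keeps one hydrogen of it)
Why: 9-BBN adds syn and anti-Markovnikov to the ring-C vinyl group to give the primary borane 14, aqueous carbonate converts 14 into its hydroxyborate, Pd(0) inserts into the only C–I bond, the alkyl group transmetalates to the arylpalladium(II) iodide, and reductive elimination forms the ring B C4–CH2 bond. The closest known reaction type is the macrocyclising B-alkyl Suzuki–Miyaura coupling of an alkene-tethered aryl iodide. The one ring closed is the 18-membered macrocycle, formed end to end by intramolecular sp3–sp2 coupling through a 19-membered palladacycle that contracts on reductive elimination. No stereocentre is created, and the (S)-silyloxy carbon is remote from every reacting atom and keeps its configuration. The step needs terminal regioselectivity in the hydroboration, secured by the bulk of 9-BBN on a monosubstituted styrene, and cyclisation over oligomerisation, secured by slow addition into dilute catalyst, by the flexible sp3 chain that can fold around the bent C–O–D ether, and by the unhindered para position of ring B. Reductive elimination must also outrun β-hydride elimination, which the wide bite angle of dppf favours.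

**Step 10**
Reactants: 15 (S)-O-TBS tri-O-benzyl macrocycle
Product: 16 (S)-tri-O-benzyl macrocyclic carbinol
Conditions: TBAF (1.5 equiv), THF, 0 °C to rt
Reagents that add atoms: none
Why: Fluoride-induced desilylation, driven by Si–F bond formation, cleaves only the O–Si bond with retention, and it is run while all phenols are still benzylated so that the basic medium cannot open a para-quinone methide pathway.

**Step 11**
Reactants: 16 (S)-tri-O-benzyl macrocyclic carbinol
Product: 17 target CNP0333307.1, the (S)-configured macrocyclic bis(bibenzyl) with three phenolic OH groups and the benzylic carbinol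
Conditions: H2 (1 atm), 10 % Pd/C, EtOAc, rt, stopped at full conversion; filtration through Celite, concentration below 30 °C
Reagents that add atoms: none
Why: Catalytic hydrogenolysis under neutral conditions, in which aryl benzyl ethers are cleaved on Pd/C far more readily than a secondary benzylic alcohol, so the three phenols should be released while the (S)-carbinol and both diaryl ethers persist.

**Compound list**

1 | 2-fluoro-3-hydroxybenzaldehyde | O=Cc1cccc(O)c1F | starting material
2 | 3-(benzyloxy)-2-fluorobenzaldehyde | O=Cc1cccc(OCc2ccccc2)c1F | intermediate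
3 | 3-hydroxyphenylacetic acid | OC(=O)Cc1cccc(O)c1 | starting material
4 | 2-{3-[2-(benzyloxy)-6-formylphenoxy]phenyl}acetic acid | OC(=O)Cc1cccc(Oc2c(C=O)cccc2OCc2ccccc2)c1 | intermediate
5 | 2-{3-[2-(benzyloxy)-6-ethenylphenoxy]phenyl}acetic acid | OC(=O)Cc1cccc(Oc2c(C=C)cccc2OCc2ccccc2)c1 | intermediate
6 | methyl gallate | COC(=O)c1cc(O)c(O)c(O)c1 | starting material
7 | methyl 3,4-bis(benzyloxy)-5-hydroxybenzoate | COC(=O)c1cc(O)c(OCc2ccccc2)c(OCc2ccccc2)c1 | intermediate
8 | 1,4-diiodobenzene | Ic1ccc(I)cc1 | starting material
9 | methyl 3,4-bis(benzyloxy)-5-(4-iodophenoxy)benzoate | COC(=O)c1cc(OCc2ccccc2)c(OCc2ccccc2)c(Oc2ccc(I)cc2)c1 | intermediate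
10 | β-keto acid, 3-[3,4-bis(benzyloxy)-5-(4-iodophenoxy)phenyl]-2-{3-[2-(benzyloxy)-6-ethenylphenoxy]phenyl}-3-oxopropanoic acid (racemic at C2, centre lost on decarboxylation, not isolated) | OC(=O)C(c1cccc(Oc2c(C=C)cccc2OCc2ccccc2)c1)C(=O)c1cc(OCc2ccccc2)c(OCc2ccccc2)c(Oc2ccc(I)cc2)c1 | intermediate
11 | 1-[3,4-bis(benzyloxy)-5-(4-iodophenoxy)phenyl]-2-{3-[2-(benzyloxy)-6-ethenylphenoxy]phenyl}ethan-1-one | C=Cc1cccc(OCc2ccccc2)c1Oc1cccc(c1)CC(=O)c1cc(OCc2ccccc2)c(OCc2ccccc2)c(c1)Oc1ccc(I)cc1 | intermediate
12 | (1S)-1-[3,4-bis(benzyloxy)-5-(4-iodophenoxy)phenyl]-2-{3-[2-(benzyloxy)-6-ethenylphenoxy]phenyl}ethan-1-ol | C=Cc1cccc(OCc2ccccc2)c1Oc1cccc(c1)C[C@H](O)c1cc(OCc2ccccc2)c(OCc2ccccc2)c(c1)Oc1ccc(I)cc1 | intermediate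
13 | (S)-tert-butyldimethylsilyl ether of 12 (ring-C vinyl, ring-B iodide) | C=Cc1cccc(OCc2ccccc2)c1Oc1cccc(c1)C[C@H](O[Si](C)(C)C(C)(C)C)c1cc(OCc2ccccc2)c(OCc2ccccc2)c(c1)Oc1ccc(I)cc1 | intermediate
14 | (S)-B-alkyl-9-BBN borane, the vinyl group of 13 converted into CH2CH2–B(9-BBN) (not isolated) | C(CB1C2CCCC1CCC2)c1cccc(OCc2ccccc2)c1Oc1cccc(c1)C[C@H](O[Si](C)(C)C(C)(C)C)c1cc(OCc2ccccc2)c(OCc2ccccc2)c(c1)Oc1ccc(I)cc1 | intermediate
15 | (S)-O-TBS tri-O-benzyl macrocycle (18-membered; OBn at C3 and C4 of ring A and at C3 of ring C) | c3ccccc3COc1cc2cc(c1OCc3ccccc3)Oc1ccc(cc1)CCc1cccc(OCc3ccccc3)c1Oc1cccc(c1)C[C@@H]2O[Si](C)(C)C(C)(C)C | intermediate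
16 | (S)-tri-O-benzyl macrocyclic carbinol | c3ccccc3COc1cc2cc(c1OCc3ccccc3)Oc1ccc(cc1)CCc1cccc(OCc3ccccc3)c1Oc1cccc(c1)C[C@@H]2O | intermediate
17 | CNP0333307.1, (S)-macrocyclic bis(bibenzyl) triphenol carbinol | Oc1cc2cc(c1O)Oc1ccc(cc1)CCc1cccc(O)c1Oc1cccc(c1)C[C@@H]2O | target

**Step count**

Total: 11 steps. Longest linear sequence: 9 steps (1 → 2 → 4 → 5 → 11 → 12 → 13 → 15 → 16 → 17). The ring A/B branch (6 → 7 → 9) joins at step 6.

**Steps most likely to fail**

1. **Step 9.** Intermolecular coupling may outpace ring closure. The alkyl group may also be lost by protodeboronation or by β-hydride elimination after transmetalation, or the C–I bond may be reduced. The fallback sets out from 13 and closes the same ring B C4–carbon bond without boron. An intramolecular Mizoroki–Heck reaction (Pd(OAc)2, P(o-tol)3, K2CO3, DMF, 90 °C, slow addition at high dilution) would arylate the terminal vinyl carbon and give the macrocyclic (E)-stilbene F1. Diimide (TsNHNH2, NaOAc, THF/H2O, reflux) would then saturate the new C=C bond without touching the benzyl ethers, the silyl ether or the stereocentre. The route is rejoined at 15.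

2. **Step 5.** The remaining C–I bond of the product may be etherified a second time, the flanked and electron-poor phenol may couple sluggishly, and the ester may be hydrolysed at 90 °C. The fallback sets out from 7 and uses an oxidative Chan–Lam coupling with commercial 4-iodophenylboronic acid (Cu(OAc)2, pyridine, 4 Å molecular sieves, CH2Cl2, air, rt). The C–O bond then forms at the C–B carbon, and the C–I bond is inert to copper(II) at room temperature, so only one coupling is possible. The route is rejoined directly at 9, and no compound outside the list arises (F0).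

3. **Step 11.** The benzylic C–OH bond, activated by the para oxygen of ring A, may be hydrogenolysed, or it may ionise with erosion of configuration as the phenols are set free. The fallback sets out from 15 and reverses the two deprotections. Hydrogenolysis (H2, Pd/C, EtOAc, rt) is run while the carbinol oxygen still carries its bulky silyl group, which should keep this C–O bond away from the catalyst surface, and gives the O-TBS triphenol macrocycle F2. Buffered fluoride (TBAF/AcOH 1:1, THF, 0 °C to rt) then removes the silyl group without forming phenoxides. The route is rejoined at 17.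

**Further compounds**

F1 | step 9 | (S)-O-TBS tri-O-benzyl macrocyclic (E)-stilbene | c3ccccc3COc1cc2cc(c1OCc3ccccc3)Oc1ccc(cc1)/C=C/c1cccc(OCc3ccccc3)c1Oc1cccc(c1)C[C@@H]2O[Si](C)(C)C(C)(C)C
F0 | step 5 | none | none
F2 | step 11 | (S)-O-TBS triphenol macrocycle | Oc1cc2cc(c1O)Oc1ccc(cc1)CCc1cccc(O)c1Oc1cccc(c1)C[C@@H]2O[Si](C)(C)C(C)(C)C
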